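Take the mM of Z as your money: each mM of X costs two of them, one to put a first Z on E and one to put a second on the mono adduct. So X, in percent of the E charged, stands under the charge of Z divided by twice the charge of E. For blue that gives 75.0%, and this number is the ceiling, Z charged over twice E charged. With the ceiling below 100 percent, Z is the limiting reagent for X.

| flask | E | Z | remark | time |
|---|---|---|---|---|
| alpha | 14 mM | 6.6 mM | run made earlier |  |
| theta | 14 mM | 93 mM | run made earlier |  |
| epsilon | 23 mM | 14 mM | run made earlier |  |
| teal | 8.0 mM | 8.00 mM |  | 40 min |
| grey | 10 mM | 5.00 mM |  | 40 min |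
| violet | 30 mM | 8.00 mM |  | 40 min |
| blue | 40 mM | 60.0 mM |  | 40 min |
| amber | 14 mM | 14.0 mM |  | 40 min |

- alpha (time / min: X / %, E / %): 3.00: 0.6, 91.7; 5.00: 0.9, 87.2; 8.00: 0.7, 81.7; 12.0: 0.9, 78.3; 15.0: 3.0, 73.2; 25.0: 3.1, 66.9; 40.0: 3.9, 61.1
- theta (time / min: X / %, E / %): 6.00: 37.7, 10.6; 12.0: 40.4, 3.2; 15.0: 36.1, 2.1; 25.0: 19.8, 2.3; 30.0: 11.4, 0; 40.0: 8.1, 0.4
- epsilon (time / min: X / %, E / %): 3.00: 0.4, 82.2; 6.00: 1.0, 74.0; 12.0: 6.2, 59.9; 20.0: 6.2, 51.6; 40.0: 8.8, 48.0

(each reading ± 1 percentage point)

- a reading or a percentage of X counts all its forms, free or not
- a reading of E is of its free form alone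

1. ranking by amount of X, in percent of the E charged, from high to low, at 40 min (teal / grey / violet / blue / amber)
2. the amount of X, in percent of the E charged of the flask you put first, at 40 min
3. the amount of X, in percent of the E charged of the flask you put last, at 40 min

As a bench rule the ceiling gives a ranking: blue first, then amber and teal, both at 50.0%, then grey at 25.0% and violet at 13.3%. I put amber before teal because its charges are larger, so I expect its steps to run faster. The ceiling is no estimate of the amount, though: alpha's ceiling is 23.6%, yet X reads only 3.9% at 40.0 min.

The other end is theta, whose ceiling of 332% lies past the border at 100, so the rule is silent there. In theta X reads 40.4% at 12.0 min, then falls to 8.1% at 40.0 min, so something goes on consuming X. Z stands well above what X needs in theta, so up to that peak, as far as the readings show it, I treat the steps as roughly pseudo-first-order, and I read its height as a matter of the ratio of making to consuming more than of the level of Z.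

Joining the ends, I take the lower of ceiling and peak for blue: 75.0% against a reading of 40.4%. Blue's charge of Z times 40 min is 2.15 times theta's up to that reading, though blue's Z falls as it is spent, so I expect blue to arrive near the peak. My figure is therefore about 40.4%.

The forecast says blue > amber > teal > grey > violet, with 31% on top and 1.7% last, and among its grounds stands that “X is then consumed by more Z”. Its order is mine, but its top lies below my figure.

The flasks give blue > amber > teal > grey > violet, from 39.2% in blue to 1.99% in violet.

    Z + X → Q + G (k = 0.0279 M⁻¹ s⁻¹)
    E + Z → J + G (k = 0.0808 M⁻¹ s⁻¹)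
    Z + J → X + G (k = 0.0474 M⁻¹ s⁻¹)
    E + X ⇌ D, settled at all times (K = 63.9 M⁻¹)

Blue's X is 52.3% of its ceiling of 75.0%, with Z down to 2.42% of its own charge at 40.0 min. A neighbouring flask, blue with 240 mM of Z, has a ceiling of 300%, past the border, and at 40.0 min it holds X at 0.0730% and Q, the tris adduct, at 99.9%.

All runs were computed from invented constants; the scatter is artificial.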